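**Strategy.** The benzophenone carbonyl is disconnected on its ring A side: an aryllithium of ring A (from an aryl bromide carrying the masked aldehyde and the prenyl ether) adds to a chromene-8-carbaldehyde, and oxidation gives the ketone. The 2,2-dimethyl-2H-pyran ring fused to ring B (O1, C2, C3, C4, C4a, C8a) is not cyclised from an open chain but grown from the furan ring of a benzofuran. Reductive lithiation breaks the O1–C2 vinyl ether bond, the (Z)-alkenyllithium takes up acetone as the new quaternary C2, and acid re-closes O1 onto it: a one-carbon ring expansion that installs the gem-dimethyl carbon and inherits the cis C3=C4 geometry from the five-membered ring. The precursor is 6-(methoxymethoxy)benzofuran.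

Key step: step 2

Remark: the target is treated as the open keto aldehyde drawn (a ring–chain equilibrium with a cyclic hemiacetal is possible and is not treated separately); benzofuran-6-ol and 1-bromo-2,5-dimethoxy-4-methylbenzene are taken as commercial.

**Step 1**
Reactants: 1 benzofuran-6-ol
Product: 2 6-(methoxymethoxy)benzofuran
Conditions: NaH, MOMCl, THF, 0 °C to rt
Reagents that add atoms: chloromethyl methyl ether (MOMCl), COCCl
Why: Williamson-type O-alkylation of the sodium phenoxide with the reactive α-chloro ether should give the acetal ether, which tolerates organolithium chemistry and later directs lithiation.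

**Step 2**
Reactants: 2 6-(methoxymethoxy)benzofuran
Product: 5 7-(methoxymethoxy)-2,2-dimethyl-2H-chromene, via dilithiated ring-opened phenoxide 3 (not isolated), via (Z)-diol 4 (not isolated)
Conditions: Li powder, 4,4'-di-tert-butylbiphenyl (5 mol %), THF, 0 °C; filter; acetone, −78 °C; H2O work-up; then pyridinium p-toluenesulfonate (cat.), toluene, 50 °C
Reagents that add atoms: acetone, CC(C)=O
Why: Two electrons from Li, shuttled by the biphenyl radical anion, enter the benzofuran π-system and expel the phenoxide from C2, so the O1–C2 vinyl ether bond breaks and the (Z)-alkenyllithium 3 forms with the cis geometry of the five-membered ring intact; its carbanionic carbon adds to acetone, whose carbonyl carbon becomes C2 of the pyran, and mild acid ionises the tertiary allylic alcohol of 4 to an allyl cation (an o-quinone methide after proton loss) that the phenol oxygen captures. The closest known reaction type is the arene-catalysed reductive lithiation and ring opening of benzofurans with carbonyl trapping and cyclodehydration to 2H-chromenes. The pyran ring closes by O1–C2 bond formation, a 6-endo attack of the phenol on the allyl cation or, equivalently, an oxa-6π electrocyclisation of the o-quinone methide. No stereocentre is formed, and the C3=C4 geometry is fixed by the ring of origin. The step needs cleavage of the vinyl C2–O1 bond in preference to the aryl C8a–O1 bond and to the acetal ether, which the better leaving group (phenoxide) and the low temperature should secure, and addition to acetone in preference to its enolisation, which the low temperature favours.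

**Step 3**
Reactants: 5 7-(methoxymethoxy)-2,2-dimethyl-2H-chromene
Product: 7 7-(methoxymethoxy)-2,2-dimethyl-2H-chromene-8-carbaldehyde, via 8-lithiochromene 6 (not isolated)
Conditions: n-BuLi, THF, 0 °C; DMF, −78 °C to rt; H2O
Reagents that add atoms: N,N-dimethylformamide (DMF), CN(C)C=O
Why: Directed ortho-metalation should occur at C8, the only C–H flanked by the ring oxygen O1 and the methoxymethoxy group, and the aryllithium is formylated by DMF (Bouveault-type formylation).

**Step 4**
Reactants: 8 1-bromo-2,5-dimethoxy-4-methylbenzene
Product: 9 2-bromo-5-methylbenzene-1,4-diol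
Conditions: BBr3, CH2Cl2, −78 °C to rt; H2O
Reagents that add atoms: none
Why: Lewis acid-mediated cleavage of both aryl methyl ethers (BBr3 demethylation) frees the hydroquinone, whose bromine already marks the ring carbon that will carry the ketone.

**Step 5**
Reactants: 9 2-bromo-5-methylbenzene-1,4-diol
Product: 10 5-bromo-4-(methoxymethoxy)-2-methylphenol
Conditions: K2CO3 (1.0 equiv), MOMCl (1.0 equiv), acetone, 0 °C
Reagents that add atoms: chloromethyl methyl ether (MOMCl), COCCl
Why: Williamson-type etherification under acidity control: the hydroxyl ortho to bromine is markedly the more acidic, so with one equivalent of K2CO3 mainly its phenoxide is present and is captured by the highly reactive chloro ether.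

**Step 6**
Reactants: 10 5-bromo-4-(methoxymethoxy)-2-methylphenol
Product: 11 6-bromo-2-hydroxy-5-(methoxymethoxy)-3-methylbenzaldehyde
Conditions: MgCl2, Et3N, (CH2O)n, MeCN, reflux; aq NH4Cl
Reagents that add atoms: paraformaldehyde (as formaldehyde), C=O
Why: Magnesium phenoxide-directed ortho-formylation (Casnati–Skattebøl reaction) can only reach the one free ortho position, between the hydroxyl and the bromine, because the other ortho position carries the methyl group.

**Step 7**
Reactants: 11 6-bromo-2-hydroxy-5-(methoxymethoxy)-3-methylbenzaldehyde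
Product: 12 6-bromo-5-(methoxymethoxy)-3-methyl-2-[(3-methylbut-2-en-1-yl)oxy]benzaldehyde
Conditions: prenyl bromide, K2CO3, DMF, rt
Reagents that add atoms: 1-bromo-3-methylbut-2-ene (prenyl bromide), CC(C)=CCBr
Why: Williamson ether synthesis on the only free phenol with an allylic bromide should place the prenyl ether unambiguously.

**Step 8**
Reactants: 12 6-bromo-5-(methoxymethoxy)-3-methyl-2-[(3-methylbut-2-en-1-yl)oxy]benzaldehyde
Product: 13 1-bromo-2-(dimethoxymethyl)-6-(methoxymethoxy)-4-methyl-3-[(3-methylbut-2-en-1-yl)oxy]benzene
Conditions: HC(OMe)3, MeOH, pyridinium p-toluenesulfonate (cat.), rt; Et3N quench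
Reagents that add atoms: trimethyl orthoformate, COC(OC)OC; methanol, CO
Why: Acid-catalysed acetalisation, driven by the orthoformate as water scavenger, masks the aldehyde against the aryllithium of step 9 under conditions mild enough for the acetal ether and the prenyl ether.

**Step 9**
Reactants: 13 1-bromo-2-(dimethoxymethyl)-6-(methoxymethoxy)-4-methyl-3-[(3-methylbut-2-en-1-yl)oxy]benzene; 7 7-(methoxymethoxy)-2,2-dimethyl-2H-chromene-8-carbaldehyde
Product: 15 racemic [2-(dimethoxymethyl)-6-(methoxymethoxy)-4-methyl-3-[(3-methylbut-2-en-1-yl)oxy]phenyl][7-(methoxymethoxy)-2,2-dimethyl-2H-chromen-8-yl]methanol, via ring A aryllithium 14 (not isolated)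
Conditions: n-BuLi, THF, −78 °C; then 7, −78 to −20 °C; H2O
Reagents that add atoms: none
Why: Bromine–lithium exchange at −78 °C is faster than any deprotonation of the prenyl ether and gives an aryllithium chelated by its two ortho oxygen groups, which adds to the aldehyde (1,2-addition); the carbinol stereocentre forms without control and is erased in step 10.

**Step 10**
Reactants: 15 racemic diaryl carbinol
Product: 16 [2-(dimethoxymethyl)-6-(methoxymethoxy)-4-methyl-3-[(3-methylbut-2-en-1-yl)oxy]phenyl][7-(methoxymethoxy)-2,2-dimethyl-2H-chromen-8-yl]methanone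
Conditions: Dess–Martin periodinane, pyridine, CH2Cl2, 0 °C to rt
Reagents that add atoms: none
Why: Dess–Martin oxidation of the secondary diaryl carbinol spares both alkenes, and the pyridine buffer should keep the neighbouring dimethyl acetal from closing onto the carbinol.

**Step 11**
Reactants: 16 protected benzophenone
Product: 17 3-hydroxy-2-(7-hydroxy-2,2-dimethyl-2H-chromene-8-carbonyl)-5-methyl-6-[(3-methylbut-2-en-1-yl)oxy]benzaldehyde (CNP0150093.0)
Conditions: 2 M aq HCl, THF, rt
Reagents that add atoms: water, O
Why: Dilute aqueous acid hydrolyses the dimethyl acetal and both acetal ethers (each ortho to the ketone and therefore labile) in one operation, under conditions that the aryl prenyl ether and the chromene should tolerate.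

**Compound list**
1 | benzofuran-6-ol | Oc1ccc2ccoc2c1 | starting material
2 | 6-(methoxymethoxy)benzofuran | COCOc1ccc2ccoc2c1 | intermediate
3 | lithium (Z)-2-(2-lithioethenyl)-5-(methoxymethoxy)phenoxide | [Li]/C=C\c1ccc(OCOC)cc1O[Li] | intermediate
4 | (Z)-2-(3-hydroxy-3-methylbut-1-en-1-yl)-5-(methoxymethoxy)phenol | CC(C)(O)/C=C\c1ccc(OCOC)cc1O | intermediate
5 | 7-(methoxymethoxy)-2,2-dimethyl-2H-chromene | COCOc1ccc2C=CC(C)(C)Oc2c1 | intermediate
6 | [7-(methoxymethoxy)-2,2-dimethyl-2H-chromen-8-yl]lithium | [Li]c1c(OCOC)ccc2C=CC(C)(C)Oc12 | intermediate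
7 | 7-(methoxymethoxy)-2,2-dimethyl-2H-chromene-8-carbaldehyde | O=Cc1c(OCOC)ccc2C=CC(C)(C)Oc12 | intermediate
8 | 1-bromo-2,5-dimethoxy-4-methylbenzene | COc1cc(C)c(OC)cc1Br | starting material
9 | 2-bromo-5-methylbenzene-1,4-diol | Oc1cc(C)c(O)cc1Br | intermediate
10 | 5-bromo-4-(methoxymethoxy)-2-methylphenol | COCOc1cc(C)c(O)cc1Br | intermediate
11 | 6-bromo-2-hydroxy-5-(methoxymethoxy)-3-methylbenzaldehyde | O=Cc1c(O)c(C)cc(OCOC)c1Br | intermediate
12 | 6-bromo-5-(methoxymethoxy)-3-methyl-2-[(3-methylbut-2-en-1-yl)oxy]benzaldehyde | O=Cc1c(OCC=C(C)C)c(C)cc(OCOC)c1Br | intermediate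
13 | 1-bromo-2-(dimethoxymethyl)-6-(methoxymethoxy)-4-methyl-3-[(3-methylbut-2-en-1-yl)oxy]benzene | COC(OC)c1c(OCC=C(C)C)c(C)cc(OCOC)c1Br | intermediate
14 | [2-(dimethoxymethyl)-6-(methoxymethoxy)-4-methyl-3-[(3-methylbut-2-en-1-yl)oxy]phenyl]lithium | [Li]c1c(OCOC)cc(C)c(OCC=C(C)C)c1C(OC)OC | intermediate
15 | racemic [2-(dimethoxymethyl)-6-(methoxymethoxy)-4-methyl-3-[(3-methylbut-2-en-1-yl)oxy]phenyl][7-(methoxymethoxy)-2,2-dimethyl-2H-chromen-8-yl]methanol | COC(OC)c1c(OCC=C(C)C)c(C)cc(OCOC)c1C(O)c1c(OCOC)ccc2C=CC(C)(C)Oc12 | intermediate
16 | [2-(dimethoxymethyl)-6-(methoxymethoxy)-4-methyl-3-[(3-methylbut-2-en-1-yl)oxy]phenyl][7-(methoxymethoxy)-2,2-dimethyl-2H-chromen-8-yl]methanone | COC(OC)c1c(OCC=C(C)C)c(C)cc(OCOC)c1C(=O)c1c(OCOC)ccc2C=CC(C)(C)Oc12 | intermediate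
17 | 3-hydroxy-2-(7-hydroxy-2,2-dimethyl-2H-chromene-8-carbonyl)-5-methyl-6-[(3-methylbut-2-en-1-yl)oxy]benzaldehyde | CC(C)=CCOc1c(C)cc(O)c(C(=O)c2c(O)ccc3c2OC(C)(C)C=C3)c1C=O | target

**Step count.** Total: 11 steps. Longest linear sequence: 8 steps (steps 4 to 11, from 8 to 17). The ring B branch (steps 1 to 3) joins at step 9.

**Steps most likely to fail**

Step 2. Proton transfer from acetone to the strongly basic alkenyllithium (enolisation) may outrun carbonyl addition, and the acetal ether may be slowly cleaved on prolonged contact with lithium. The fallback sets out from 2 and replaces acetone by an electrophile that cannot be enolised. The same reductive ring opening is run briefly and 3 is quenched with CO2. On buffered acidification (aq NaH2PO4) the (Z)-3-[2-hydroxy-4-(methoxymethoxy)phenyl]prop-2-enoic acid F1 should lactonise spontaneously to 7-(methoxymethoxy)-2H-chromen-2-one F2, so the furan ring is still enlarged by one carbon. Double addition of MeLi (THF, −78 °C, with CeCl3 if conjugate addition interferes) to the lactone carbonyl of F2 then gives the diol 4, where the fallback comes back to the route. Cyclisation with pyridinium p-toluenesulfonate as in step 2 leads on to 5.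

Step 9. Addition of the doubly ortho-substituted aryllithium to the doubly ortho-substituted aldehyde may be slow, so that protonation or alkylation by the 1-bromobutane formed in the exchange overtakes C–C bond formation. The fallback sets out from 13 and reverses the polarity of the union. Bromine–lithium exchange (n-BuLi, THF, −78 °C) followed by DMF gives 2-(dimethoxymethyl)-6-(methoxymethoxy)-4-methyl-3-[(3-methylbut-2-en-1-yl)oxy]benzaldehyde F3. The 8-lithiochromene 6, made from 5 by directed ortho-metalation as in step 3, contains no alkyl halide, is stable at 0 °C and can be used in excess. Its addition to F3 comes back to the route at 15.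

Step 5. The two phenolic hydroxyls may not be discriminated well enough, giving the regioisomeric monoether and the bis-ether. The fallback sets out from 9 and fixes the regiochemistry by directed metalation instead of acidity. NaH and excess MOMCl give 1-bromo-2,5-bis(methoxymethoxy)-4-methylbenzene F4. LiN(i-Pr)2 (THF, −78 °C) removes the one ring proton flanked by bromine and an acetal oxygen, and DMF gives 2-bromo-3,6-bis(methoxymethoxy)-5-methylbenzaldehyde F5. BCl3 (1 equiv, CH2Cl2, −78 °C), chelated between the formyl oxygen and the neighbouring ether oxygen, should cleave only that acetal ether. This comes back to the route at 11 and makes step 6 unnecessary.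

**Further compounds**
F1 | step 2 | (Z)-3-[2-hydroxy-4-(methoxymethoxy)phenyl]prop-2-enoic acid | OC(=O)/C=C\c1ccc(OCOC)cc1O
F2 | step 2 | 7-(methoxymethoxy)-2H-chromen-2-one | COCOc1ccc2C=CC(=O)Oc2c1
F3 | step 9 | 2-(dimethoxymethyl)-6-(methoxymethoxy)-4-methyl-3-[(3-methylbut-2-en-1-yl)oxy]benzaldehyde | COC(OC)c1c(OCC=C(C)C)c(C)cc(OCOC)c1C=O
F4 | step 5 | 1-bromo-2,5-bis(methoxymethoxy)-4-methylbenzene | COCOc1cc(C)c(OCOC)cc1Br
F5 | step 5 | 2-bromo-3,6-bis(methoxymethoxy)-5-methylbenzaldehyde | O=Cc1c(OCOC)c(C)cc(OCOC)c1Br
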